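**Proposed total synthesis of CNP0243386.4 (daucane triol 4-vanillate) by an intramolecular cyclopropanation / divinylcyclopropane rearrangement**

Ring atoms of all bicyclic compounds carry azulene numbering: C1, C2, C3 (five-membered ring), C3a, C4 to C8 (seven-membered ring), C8a.

## Analysis of the target

The target is the 4-hydroxy-3-methoxybenzoate of a sesquiterpene triol. Its core is a trans-fused bicyclo[5.3.0]dec-7-ene: a cyclopentane (C1, C2, C3, C3a, C8a) fused to a cycloheptene (C3a to C8a, double bond C7=C8). There are five stereocenters: C3 (tertiary carbinol with isopropyl, R), C3a (ring-fusion CH, S), C4 (ester carbon, S), C6 (tertiary allylic carbinol with methyl, R) and C8a (quaternary, methyl, R). The C8a methyl, the C3 hydroxyl and the C6 methyl lie on one face; H3a, the C4 oxygen, the C6 hydroxyl and the isopropyl group lie on the other. The C3/C4 oxygens are therefore 1,3-anti and the C4/C6 oxygens are 1,3-cis on the seven-membered ring. Sensitive groups are the tertiary allylic alcohol at C6 (ionises with acid), the two β-hydroxy relationships (retro-aldol or elimination at any ketone stage), the free phenol and the aryl ester. The hard part is the quaternary C8a at the ring fusion, directly flanked by the C7=C8 double bond, inside a seven-membered ring whose stereocenters are all close to one another. The feature that the route exploits is the sequence C7=C8–C8a–C3a–C4(O): at the enol oxidation level of C4 this is a skipped diene with C8a as central sp3 atom and the C5–C6 bond opposite to it. That is the retron of a cis-divinylcyclopropane rearrangement in which C8a is the cyclopropane carbon that keeps both of its ring bonds. In addition C3, the carbinol carbon next to C3a, can have been the acceptor carbonyl of a diazo ketone, so the cyclopropane C3a–C8a–C8 can come from an intramolecular carbene addition that closes the five-membered ring.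

## Retrosynthetic reasoning

**21 to 18 and 19.** The ester C–O bond at C4 is cut last. In triol 18 only the C4 hydroxyl is secondary, so acylation with 19 needs no protection of the core. The phenol of 19 is masked as an acetate (compound 20), which ammonia removes without acid, sparing the tertiary allylic alcohol.

**18 to 17.** The C6–CH3 bond is cut. Enone 17 should accept a methyl nucleophile at C6 while the C4 alkoxide holds the metal on the lower face. The carbonyl oxygen is drawn to that face, which gives the cis-1,3-diol and puts the methyl on the face of the C8a methyl.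

**17 to 16.** The C6 carbonyl comes from a CH2 group. In 16 the C7=C8 bond has a single allylic methylene (C6), because C8a is quaternary, so the position of the allylic oxidation is not in question.

**16 to 15 to 13.** The C4–H bond is cut (hydride delivered from the C3 hydroxyl, 1,3-anti), then the C3–isopropyl bond and the C3a–H bond. In 13 the C3 ketone is the carbonyl of a vinylogous silyl ester, so an isopropyl nucleophile adds there and nowhere else. The C4 oxygen is still an enol ether, and C3a is set afterwards by protonation under thermodynamic control.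

**13 to 12 to 11 (key disconnection).** Two ring bonds are cut: C5–C6 (seven-membered ring, Cope rearrangement of cis-divinylcyclopropane 12) and C3a–C8a (five-membered ring, carbene addition). The precursor 11 is an acyclic, achiral diazo trienone. The forward reaction has to close both rings, create the quaternary C8a in one absolute configuration and leave the double bond at C7=C8 and the oxygen at C4. The cut is made here because no other pair of bonds removes both rings and the quaternary center at once.

**11 to 9 to 8 to 6 and 5.** The enol ether comes from the acetyl group of diazo diketone 9, the diazo group from diketone 8 by diazo transfer, and 8 from the dianion of 6 and allylic bromide 5. This cut puts all ten ring carbons into two cheap pieces.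

**5 to 4 to 1 and 2.** The E-trisubstituted diene, whose geometry later decides that the cyclopropane is cis-divinyl, is traced to a syn-carbometalation of alkyne 1 and a coupling with 2.

## Alternatives that were turned down

**Alternative 1:** (textbook) Cut the C7=C8 double bond. Forward key step: ring-closing metathesis of diene A1 with a ruthenium carbene (second-generation Grubbs catalyst), then esterification. Turned down because the metathesis forms one double bond and no stereocenter. All five stereocenters, among them the quaternary carbon and both tertiary carbinols, would have to be set one by one on a cyclopentane with a flexible side chain. The C6 carbinol would come from a vinyl addition to a methyl ketone with weak 1,3-induction. One olefin is a vinyl group on a quaternary carbon and the other a tertiary vinyl carbinol, both slow partners. The sequence would be clearly longer than the present one.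

**Alternative 2:** Delete C7: late one-carbon ring expansion of trans-hydrindanone A2. Forward key step: diazoalkane homologation of the six-membered ketone (Tiffeneau–Demjanov type), then dehydrogenation to 17 and methyl addition. The saturated hydrindane is easy to substitute with control, which is the attraction. Turned down because the ketone of A2 is flanked by two methylene groups of similar migratory aptitude, so two cycloheptanones are expected, and the later dehydrogenation again has two α sides. A2 itself is not close to the usual hydrindanone building blocks, which carry the oxygen next to the quaternary carbon and not next to the ring-fusion CH.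

**Alternative 3:** Cut the C6–O bond and shift the double bond: late allylic oxidation with transposition of the C6=C7 isomer A3. Forward key step: Schenck ene reaction (photo-oxygenation, then reduction of the hydroperoxide). Turned down because the trisubstituted olefin of A3 offers three sets of allylic hydrogens (C5, C8 and the C6 methyl), so three ene products are expected. The free electron-rich phenol is itself oxidised under these conditions. The step only relocates functionality: the skeleton would still have to be built first, with the double bond in the wrong place.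

Key step: step 6

Remark on the chemistry: the enantiomer of Rh2(PTAD)4 that furnishes the (8aR) series is the one used in step 6.

## Route

Step 1
Reactants: 1 prop-2-yn-1-ol; 2 bromoethene
Product: 4 (2E)-2-methylpenta-2,4-dien-1-ol, via alkenylalane 3 (not isolated)
Conditions: Me3Al (3 equiv), Cp2ZrCl2 (0.25 equiv), CH2Cl2, 0 °C to rt; then 2, ZnCl2, Pd(PPh3)4 (5 mol %), THF, rt; aq. Rochelle salt
Reagents that add atoms: trimethylaluminium, C[Al](C)C
Why: Zirconium-catalysed syn-carboalumination (Negishi) puts methyl on the internal and aluminium on the terminal alkyne carbon, which fixes the E geometry; the alkenylalane should then couple with 2 with retention under palladium catalysis (Negishi coupling).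

Step 2
Reactants: 4 (2E)-2-methylpenta-2,4-dien-1-ol
Product: 5 (3E)-5-bromo-4-methylpenta-1,3-diene
Conditions: CBr4, PPh3, CH2Cl2, 0 °C; used as a cold solution
Reagents that add atoms: carbon tetrabromide, BrC(Br)(Br)Br
Why: Appel reaction of a primary allylic alcohol under neutral conditions; displacement at the primary carbon should keep the position and geometry of the diene.

Step 3
Reactants: 6 pentane-2,4-dione; 5 (3E)-5-bromo-4-methylpenta-1,3-diene
Product: 8 (7E)-7-methyldeca-7,9-diene-2,4-dione, via dianion 7 (not isolated)
Conditions: LDA (2.2 equiv), THF, 0 °C; then 5, −78 to 0 °C; aq. NH4Cl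
Reagents that add atoms: none
Why: Alkylation of a 1,3-diketone dianion: the terminal, more basic carbanion should attack the primary allylic bromide by SN2, which leaves the E-diene untouched.

Step 4
Reactants: 8 (7E)-7-methyldeca-7,9-diene-2,4-dione
Product: 9 (7E)-3-diazo-7-methyldeca-7,9-diene-2,4-dione
Conditions: p-ABSA, Et3N, MeCN, 0 °C to rt
Reagents that add atoms: 4-acetamidobenzenesulfonyl azide, CC(=O)Nc1ccc(cc1)S(=O)(=O)N=[N+]=[N-]
Why: Regitz diazo transfer to the doubly activated methylene of a 1,3-diketone.

Step 5
Reactants: 9 (7E)-3-diazo-7-methyldeca-7,9-diene-2,4-dione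
Product: 11 (7E)-2-[(tert-butyldimethylsilyl)oxy]-3-diazo-7-methyldeca-1,7,9-trien-4-one, via lithium enolate 10 (not isolated)
Conditions: LiHMDS (1.05 equiv), THF, −78 °C; then TBSOTf, −78 °C; used without chromatography
Reagents that add atoms: tert-butyldimethylsilyl trifluoromethanesulfonate, CC(C)(C)[Si](C)(C)OS(=O)(=O)C(F)(F)F
Why: Kinetic deprotonation of the diazo diketone by a hindered amide should favour the acetyl methyl over the chain methylene, and O-silylation of the enolate gives the siloxyvinyl diazo ketone (silyl enol ether formation as used for siloxyvinyl diazoacetates).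

Step 6
Reactants: 11 (7E)-2-[(tert-butyldimethylsilyl)oxy]-3-diazo-7-methyldeca-1,7,9-trien-4-one
Product: 13 (8aR)-4-[(tert-butyldimethylsilyl)oxy]-8a-methyl-1,2,5,6-tetrahydroazulen-3(8aH)-one, via divinylcyclopropane 12 (not isolated)
Conditions: Rh2(PTAD)4 (dirhodium tetrakis[(1-adamantyl)(N-phthalimido)acetate], 1 mol %; whichever enantiomer gives the (8aR) product), toluene, slow addition of 11 at −20 °C; then rt to 50 °C
Reagents that add atoms: none
Why: Rh2(PTAD)4 should decompose 11 with loss of N2 to a donor/acceptor vinylcarbenoid at C3a (atoms named by their place in 13), flanked by the C3 ketone and the siloxyvinyl group; it adds across the tethered C8a=C8 double bond and so closes the five-membered ring as bicyclo[3.1.0]hexan-2-one 12 ([2+1] addition through the three-atom tether C1–C2–C3, the terminal vinyl group being out of reach). Because the alkene is E and the tether can only be cis-fused, the vinyl group on C8 is forced exo, cis to the siloxyvinyl group on C3a, so 12 is a cis-divinylcyclopropane. It should undergo the Cope rearrangement through the boat transition state at or slightly above room temperature, forming C5–C6 and cleaving C3a–C8; this closes the seven-membered ring by a [3,3]-sigmatropic shift as the 1,4-diene C3a=C4(OSi)/C7=C8, and both reacting termini are CH2, so only hydrogens point inward. The closest known reaction type is the dirhodium-carboxylate-catalysed tandem cyclopropanation/Cope rearrangement of vinyl diazo carbonyl compounds with dienes (formal (4+3) cycloaddition), known inter- and intramolecularly and in enantioselective form, together with the intramolecular cyclopropanation of diazo ketones to bicyclo[3.1.0]hexanones. C8a is the only stereocenter left in 13; the chiral catalyst sets it when the carbenoid selects one face of the C8a=C8 bond, and the rearrangement, which does not touch the bonds from C8a to methyl and to C1, passes it on unchanged. The step needs cyclopropanation to outrun thermal 1,5-cyclisation of the vinyl diazo compound to a pyrazole (slow addition, low temperature) and a Cope rearrangement faster than the 1,5-hydrogen shift from the cis methyl group (favoured by the unsubstituted termini and the siloxy donor).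

Step 7
Reactants: 13 (8aR)-4-[(tert-butyldimethylsilyl)oxy]-8a-methyl-1,2,5,6-tetrahydroazulen-3(8aH)-one
Product: 15 (3R,3aR,8aR)-3-hydroxy-8a-methyl-3-(propan-2-yl)-2,3,3a,5,6,8a-hexahydroazulen-4(1H)-one, via carbinol 14 (not isolated)
Conditions: i-PrLi, CeCl3, THF, −78 °C; AcOH (1 equiv), −78 °C; then TBAF/AcOH (1:1), THF, 0 °C
Reagents that add atoms: isopropyllithium, CC(C)[Li]
Why: 1,2-Addition of the weakly basic organocerium to the carbonyl of the vinylogous silyl ester, expected anti to the pseudo-axial C8a methyl (C8, tied back into the seven-membered ring, is pseudo-equatorial), which gives the 3R carbinol with hydroxyl cis to that methyl. Buffered fluoride then cleaves the silyl enol ether; protonation at C3a under equilibrating conditions should give the trans-fused ketone, in which C4 is trans to the isopropyl group and the hydroxyl can hydrogen-bond to the ketone.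

Step 8
Reactants: 15 (3R,3aR,8aR)-3-hydroxy-8a-methyl-3-(propan-2-yl)-2,3,3a,5,6,8a-hexahydroazulen-4(1H)-one
Product: 16 (3R,3aS,4S,8aR)-8a-methyl-3-(propan-2-yl)-1,2,3,3a,4,5,6,8a-octahydroazulene-3,4-diol
Conditions: Me4NBH(OAc)3, MeCN/AcOH, −20 °C
Reagents that add atoms: none
Why: Evans–Saksena reduction: the C3 hydroxyl exchanges onto boron and delivers hydride intramolecularly to the face of the C4 ketone on its own side, the methyl-bearing face that external hydride cannot reach, which should give the 1,3-anti diol with the 4S configuration.

Step 9
Reactants: 16 (3R,3aS,4S,8aR)-8a-methyl-3-(propan-2-yl)-1,2,3,3a,4,5,6,8a-octahydroazulene-3,4-diol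
Product: 17 (3R,3aS,4S,8aR)-3,4-dihydroxy-8a-methyl-3-(propan-2-yl)-2,3,3a,4,5,8a-hexahydroazulen-6(1H)-one
Conditions: Rh2(cap)4 (dirhodium tetrakis(caprolactamate), 1 mol %), t-BuOOH, K2CO3, CH2Cl2, rt
Reagents that add atoms: tert-butyl hydroperoxide, CC(C)(C)OO
Why: Radical allylic oxidation by tert-butylperoxyl radicals; C6 is the only allylic methylene of the C7=C8 bond (C8a is quaternary), and the weaker allylic C–H should react before the carbinol C–H at C4.

Step 10
Reactants: 17 (3R,3aS,4S,8aR)-3,4-dihydroxy-8a-methyl-3-(propan-2-yl)-2,3,3a,4,5,8a-hexahydroazulen-6(1H)-one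
Product: 18 (3R,3aS,4S,6R,8aR)-6,8a-dimethyl-3-(propan-2-yl)-1,2,3,3a,4,5,6,8a-octahydroazulene-3,4,6-triol
Conditions: MeMgBr (4 equiv), CH2Cl2/Et2O, −78 °C; aq. NH4Cl
Reagents that add atoms: methylmagnesium bromide, C[Mg]Br
Why: Chelation-controlled Grignard 1,2-addition: the magnesium alkoxide at C4 binds the C6 carbonyl oxygen and pulls it onto the lower face, so the only open trajectory for methyl is from the upper face; this should give the cis-1,3-diol (6R) with the methyl cis to the C8a methyl.

Step 11
Reactants: 18 (3R,3aS,4S,6R,8aR)-6,8a-dimethyl-3-(propan-2-yl)-1,2,3,3a,4,5,6,8a-octahydroazulene-3,4,6-triol; 19 4-(acetyloxy)-3-methoxybenzoic acid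
Product: 20 (3R,3aS,4S,6R,8aR)-3,6-dihydroxy-6,8a-dimethyl-3-(propan-2-yl)-1,2,3,3a,4,5,6,8a-octahydroazulen-4-yl 4-(acetyloxy)-3-methoxybenzoate
Conditions: EDC·HCl, DMAP, CH2Cl2, rt
Reagents that add atoms: none
Why: Steglich esterification; only the secondary C4 hydroxyl should be acylated, the two tertiary hydroxyls being far less reactive, and the neutral conditions spare the tertiary allylic alcohol.

Step 12
Reactants: 20 (3R,3aS,4S,6R,8aR)-3,6-dihydroxy-6,8a-dimethyl-3-(propan-2-yl)-1,2,3,3a,4,5,6,8a-octahydroazulen-4-yl 4-(acetyloxy)-3-methoxybenzoate
Product: 21 (3R,3aS,4S,6R,8aR)-3,6-dihydroxy-6,8a-dimethyl-3-(propan-2-yl)-1,2,3,3a,4,5,6,8a-octahydroazulen-4-yl 4-hydroxy-3-methoxybenzoate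
Conditions: NH3, MeOH, 0 °C
Reagents that add atoms: none
Why: Aminolysis of the aryl acetate, an activated ester that should cleave far faster than the hindered, electron-rich benzoate at C4; no acid touches the tertiary allylic alcohol.

## Compound list

1 | prop-2-yn-1-ol | C#CCO | starting material
2 | bromoethene | C=CBr | starting material
3 | [(1E)-3-(dimethylalumanyloxy)-2-methylprop-1-en-1-yl]dimethylalumane | C[Al](C)/C=C(\C)CO[Al](C)C | intermediate (not isolated)
4 | (2E)-2-methylpenta-2,4-dien-1-ol | C=C/C=C(\C)CO | intermediate
5 | (3E)-5-bromo-4-methylpenta-1,3-diene | C=C/C=C(\C)CBr | intermediate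
6 | pentane-2,4-dione | CC(=O)CC(C)=O | starting material
7 | dilithium 1,3-dianion of pentane-2,4-dione | [Li+].[Li+].[CH2-]C(=O)[CH-]C(C)=O | intermediate (not isolated)
8 | (7E)-7-methyldeca-7,9-diene-2,4-dione | CC(=O)CC(=O)CC/C(C)=C/C=C | intermediate
9 | (7E)-3-diazo-7-methyldeca-7,9-diene-2,4-dione | CC(=O)C(=[N+]=[N-])C(=O)CC/C(C)=C/C=C | intermediate
10 | lithium (7E)-3-diazo-7-methyl-4-oxodeca-1,7,9-trien-2-olate | [Li+].[O-]C(=C)C(=[N+]=[N-])C(=O)CC/C(C)=C/C=C | intermediate (not isolated)
11 | (7E)-2-[(tert-butyldimethylsilyl)oxy]-3-diazo-7-methyldeca-1,7,9-trien-4-one | C=C(O[Si](C)(C)C(C)(C)C)C(=[N+]=[N-])C(=O)CC/C(C)=C/C=C | intermediate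
12 | (1S,5R,6R)-1-{1-[(tert-butyldimethylsilyl)oxy]ethenyl}-6-ethenyl-5-methylbicyclo[3.1.0]hexan-2-one | C=C(O[Si](C)(C)C(C)(C)C)[C@@]12C(=O)CC[C@]1(C)[C@H]2C=C | intermediate (not isolated)
13 | (8aR)-4-[(tert-butyldimethylsilyl)oxy]-8a-methyl-1,2,5,6-tetrahydroazulen-3(8aH)-one | CC(C)(C)[Si](C)(C)OC1=C2C(=O)CC[C@]2(C)C=CCC1 | intermediate
14 | (3R,8aR)-4-[(tert-butyldimethylsilyl)oxy]-8a-methyl-3-(propan-2-yl)-1,2,3,5,6,8a-hexahydroazulen-3-ol | CC(C)(C)[Si](C)(C)OC1=C2[C@](O)(C(C)C)CC[C@]2(C)C=CCC1 | intermediate (not isolated)
15 | (3R,3aR,8aR)-3-hydroxy-8a-methyl-3-(propan-2-yl)-2,3,3a,5,6,8a-hexahydroazulen-4(1H)-one | O=C1CCC=C[C@@]2(C)CC[C@@](O)(C(C)C)[C@H]12 | intermediate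
16 | (3R,3aS,4S,8aR)-8a-methyl-3-(propan-2-yl)-1,2,3,3a,4,5,6,8a-octahydroazulene-3,4-diol | O[C@H]1CCC=C[C@@]2(C)CC[C@@](O)(C(C)C)[C@H]12 | intermediate
17 | (3R,3aS,4S,8aR)-3,4-dihydroxy-8a-methyl-3-(propan-2-yl)-2,3,3a,4,5,8a-hexahydroazulen-6(1H)-one | O[C@H]1CC(=O)C=C[C@@]2(C)CC[C@@](O)(C(C)C)[C@H]12 | intermediate
18 | (3R,3aS,4S,6R,8aR)-6,8a-dimethyl-3-(propan-2-yl)-1,2,3,3a,4,5,6,8a-octahydroazulene-3,4,6-triol | O[C@H]1C[C@@](C)(O)C=C[C@@]2(C)CC[C@@](O)(C(C)C)[C@H]12 | intermediate
19 | 4-(acetyloxy)-3-methoxybenzoic acid | COc1cc(C(=O)O)ccc1OC(C)=O | starting material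
20 | (3R,3aS,4S,6R,8aR)-3,6-dihydroxy-6,8a-dimethyl-3-(propan-2-yl)-1,2,3,3a,4,5,6,8a-octahydroazulen-4-yl 4-(acetyloxy)-3-methoxybenzoate | COc1cc(C(=O)O[C@H]2C[C@@](C)(O)C=C[C@@]3(C)CC[C@@](O)(C(C)C)[C@H]23)ccc1OC(C)=O | intermediate
21 | (3R,3aS,4S,6R,8aR)-3,6-dihydroxy-6,8a-dimethyl-3-(propan-2-yl)-1,2,3,3a,4,5,6,8a-octahydroazulen-4-yl 4-hydroxy-3-methoxybenzoate | COc1cc(C(=O)O[C@H]2C[C@@](C)(O)C=C[C@@]3(C)CC[C@@](O)(C(C)C)[C@H]23)ccc1O | target

## Step count and least certain steps

Total step count: 12. Longest linear sequence: 12 steps (1 to 21); 2, 6 and 19 are bought.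

**Step 6 (key step).** The enantioface discrimination by a ketone-acceptor vinylcarbenoid delivered through a short tether may be insufficient. The diazo compound may also be diverted by thermal cyclisation to a pyrazole, or the cyclopropane by a 1,5-hydrogen shift from the cis methyl group if the Cope rearrangement needs heating. Fallback: from 11, the tandem reaction is run with achiral Rh2(esp)2 (dirhodium bis(α,α,α′,α′-tetramethyl-1,3-benzenedipropionate)) in CH2Cl2 at 0 °C, which removes the constraint of a matched chiral catalyst and should give 13 together with its (8aS) enantiomer F1. The two are separated by preparative chromatography on a chiral stationary phase, and the route is rejoined at 13.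

**Step 5.** Deprotonation may not discriminate well enough between the acetyl methyl and the chain methylene, which would give the regioisomeric enol ether. Fallback by symmetry: from 6, diazo transfer (p-ABSA, Et3N) gives 3-diazopentane-2,4-dione F2, whose two methyl groups are equivalent. One equivalent of TBSOTf/Et3N gives 4-[(tert-butyldimethylsilyl)oxy]-3-diazopent-4-en-2-one F3. Its only remaining enolisable position is deprotonated with LiHMDS at −78 °C and alkylated with 5, which leads to 11 with the regiochemistry fixed.

**Step 7.** Facial selectivity at C3 may be poor, because the two substituents on C8a that flank the ketone differ only moderately in size. The tertiary allylic alcohol may also ionise on work-up with loss of water to the transposed enone. Fallback by thermodynamic instead of kinetic control: the (3S,3aR,8aR) C3 epimer F4 formed beside 15 is treated with catalytic KOt-Bu in t-BuOH at 0 °C. Retro-aldol opening to (3S)-3-methyl-3-(4-methyl-3-oxopentyl)cyclohept-4-en-1-one F5 and aldol reclosure should funnel the material to 15, the isomer with hydroxyl cis and isopropyl trans to the acyl branch, where the route is rejoined.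

**Step 8.** If the seven-membered ring holds the ketone so that the boron-bound hydride cannot reach its upper face, reduction may stall or take place from the open face and give the 4-epimer. Fallback: from 15, dissolving-metal reduction (Li, NH3, t-BuOH, THF, −78 °C) gives the thermodynamically preferred equatorial alcohol, which is the 4S alcohol 16 with the oxygen anti to the angular methyl (no new compound, F0). The isolated double bond is inert under these conditions.

**Step 9.** The secondary C4 alcohol may be over-oxidised, the allylic radical may be trapped at C8 to give a transposed enone, and the β-hydroxy enone may lose water. Fallback by an ene/[2,3] mechanism that cannot transpose and does not oxidise saturated alcohols: from 16, SeO2 (cat.)/t-BuOOH in CH2Cl2 gives the C6 allylic alcohol F6 (either C6 epimer). MnO2, which oxidises only the allylic carbinol, then gives 17.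

**Step 10.** If the chelate does not form, methyl may add from the face anti to the C8a methyl and give the 6-epimer. Conjugate addition or retro-aldol opening of the magnesium alkoxide may also compete. Fallback by oxygen delivery instead of carbon delivery: from 17, methylenation under non-basic conditions (Zn, CH2Br2, TiCl4) gives the exocyclic diene F7. Hydroxyl-directed epoxidation (VO(acac)2, t-BuOOH), guided by the homoallylic C4 hydroxyl, puts the oxygen on the lower face and gives spiro-epoxide F8. LiAlH4 opens it at the primary carbon to 18.

## Further compounds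

F1 | step 6 | (8aS)-4-[(tert-butyldimethylsilyl)oxy]-8a-methyl-1,2,5,6-tetrahydroazulen-3(8aH)-one | CC(C)(C)[Si](C)(C)OC1=C2C(=O)CC[C@@]2(C)C=CCC1
F2 | step 5 | 3-diazopentane-2,4-dione | CC(=O)C(=[N+]=[N-])C(C)=O
F3 | step 5 | 4-[(tert-butyldimethylsilyl)oxy]-3-diazopent-4-en-2-one | C=C(O[Si](C)(C)C(C)(C)C)C(=[N+]=[N-])C(C)=O
F4 | step 7 | (3S,3aR,8aR)-3-hydroxy-8a-methyl-3-(propan-2-yl)-2,3,3a,5,6,8a-hexahydroazulen-4(1H)-one | O=C1CCC=C[C@@]2(C)CC[C@](O)(C(C)C)[C@H]12
F5 | step 7 | (3S)-3-methyl-3-(4-methyl-3-oxopentyl)cyclohept-4-en-1-one | CC(C)C(=O)CC[C@@]1(C)CC(=O)CCC=C1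
F0 | step 8 | none | none
F6 | step 9 | (3R,3aS,4S,8aR)-8a-methyl-3-(propan-2-yl)-1,2,3,3a,4,5,6,8a-octahydroazulene-3,4,6-triol (C6 epimers) | O[C@H]1CC(O)C=C[C@@]2(C)CC[C@@](O)(C(C)C)[C@H]12
F7 | step 10 | (3R,3aS,4S,8aR)-8a-methyl-6-methylidene-3-(propan-2-yl)-1,2,3,3a,4,5,6,8a-octahydroazulene-3,4-diol | O[C@H]1CC(=C)C=C[C@@]2(C)CC[C@@](O)(C(C)C)[C@H]12
F8 | step 10 | (3R,3aS,4S,6R,8aR)-8a-methyl-3-(propan-2-yl)-1,2,3,3a,4,5-hexahydro-8aH-spiro[azulene-6,2'-oxirane]-3,4-diol | O[C@H]1C[C@]3(CO3)C=C[C@@]2(C)CC[C@@](O)(C(C)C)[C@H]12
A1 | alternative 1 | (1R,2S,3R)-2-[(1S,3R)-1,3-dihydroxy-3-methylpent-4-en-1-yl]-3-ethenyl-3-methyl-1-(propan-2-yl)cyclopentan-1-ol | C=C[C@@]1(C)CC[C@@](O)(C(C)C)[C@@H]1[C@@H](O)C[C@@](C)(O)C=C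
A2 | alternative 2 | (1R,3aR,7S,7aS)-1,7-dihydroxy-3a-methyl-1-(propan-2-yl)octahydro-5H-inden-5-one | O[C@H]1CC(=O)C[C@@]2(C)CC[C@@](O)(C(C)C)[C@H]12
A3 | alternative 3 | (3R,3aS,4S,8aR)-3-hydroxy-6,8a-dimethyl-3-(propan-2-yl)-1,2,3,3a,4,5,8,8a-octahydroazulen-4-yl 4-hydroxy-3-methoxybenzoate | COc1cc(C(=O)O[C@H]2CC(C)=CC[C@@]3(C)CC[C@@](O)(C(C)C)[C@H]23)ccc1O
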